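The theta run at 7 mM of J is still climbing at 80.0 min, with 61% as G, while epsilon at 110 mM creeps towards 44%, each read to 2 percentage points. The new flasks change the charge of J, and they stop at 2.0 h.

the same everywhere: X 42 µM

| run | J | remark | time |
|---|---|---|---|
| theta | 7 mM | run made earlier |  |
| epsilon | 110 mM | run made earlier |  |
| summer | 10 mM |  | 2.0 h |
| dusk | 20 mM |  | 2.0 h |
| midnight | 40 mM |  | 2.0 h |
| autumn | 80 mM |  | 2.0 h |
| winter | 150 mM |  | 2.0 h |

| theta: time / min | theta: G / % | epsilon: time / min | epsilon: G / % |
|---|---|---|---|
| 10.0 | 6 | 10.0 | 16 |
| 30.0 | 18 | 30.0 | 34 |
| 50.0 | 44 | 50.0 | 38 |
| 80.0 | 61 | 80.0 | 44 |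

(each reading ± 2 percentage points)

- amount of G at the end, in percent of the J charged for summer, dusk, midnight, autumn, winter, in this order
- how that number moves from the first to the last of them (falls all the way / falls, then rises / hardly changes / rises, then falls / rises all the way)

First setting, the charge of J. A stall at a share of the charge reads as J leaving by a second path. Suppose, as a reckoning, that chains grow at a rate following [J] and the loss follows the square of [J], with a steady number of chains. Loss over growth is then [J]/Jc, and the share of J that reaches G is ln(1 + u)/u, where u is the starting [J] over Jc. Taking epsilon's last reading as that share and solving near 3 gives u = 3.35, so Jc = 32.8 mM: the crossover concentration, the [J] at which the selectivity factor between growth and loss is one. It is a reading, and it carries the scatter of epsilon.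

Second setting, the time. Here the fraction left counts, not the fraction made. Theta's ceiling by this rule is 90.7%. Read from the last two readings, the distance to it closes at 0.0151 /min, so if that rate held, theta at 2.0 h would still have 17.9% of its ceiling to go. At the first reading epsilon, with its last reading taken as its ceiling, stands a factor of 5.49 further towards that ceiling than theta, for a factor of 15.7 in J. The reckoning takes the clock as the square root of the charge, which is rough.

Together these give, as this reckoning's own row, 76.1%, 73.8%, 64.3%, 50.5% and 37.6% from summer to winter, a steady fall.

The forecast, for which the stall suggested that “the active centres die after a limited number of turnovers, or that a similar capacity limit applies”, gave 80%, 83%, 72%, 57% and 36%, so its row, unlike the reckoning here, rises, then falls.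

The flasks give 74.3%, 69.8%, 61.5%, 50.7% and 40.0%: the row falls all the way.

    J + D → G + D, rate k1*[D]*[J] (k = 910 /M/min)
    2 J → E (k = 0.380 /M/min)
    L ⇌ G, rate k3*(cs3 - [G]) while solid is left; crystals form when [G] > cs3 (solubility = 11.0 mM, k = 1.70 /min)
    J + X → D + G (k = 2.80 /M/min)

The step from two J to E is the main reason winter stops where it does: taken away, G at the end goes from 40.0% to 98.9%. In winter E holds 59.8% of the J charged, and the Jc of 32.8 mM gave 37.6% against 40.0%. In autumn, the neighbour, the same Jc gave 50.5% against 50.7%, with 48.9% of the J charged standing as E.

The numbers in the tables are calculated with constants of no real substance; scatter was added.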